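**Plan**

1. Labels: ring A = cyclohexenol with C(a) carbinol carbon, C(b) methyl-bearing alkene carbon, C(c) alkene carbon carrying the CH2CH2 linker, C(d) quaternary carbon, C(e) and C(f) CH2; ring B = cyclohexane with C(p) CH carrying the linker, C(q) angular C–Me, C(r) ring-fusion CH–O, C(s) and C(t) CH2, C(u) C(Me)OH; ring C = oxepane (O, CMe2, CHOH, two CH2, C(q), C(r)).
2. Cuts: C(a)–O (enone reduction); C(b) with its methyl taken out as chloro(methyl)carbene, which contracts ring A to a cyclopentanone enol silane; linker CH2–C(c) (aldol condensation, then 1,4-reduction); C(d)–CH3 (conjugate addition); in the other half the oxepane O–CMe2 bond (epoxide opening), C(p)–linker (Claisen) and the C(u)–O bond (lactonisation).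
3. Enabling feature: C(a)(O)–C(b)(Me)=C(c) is a 2-methylcyclohex-2-enone retron. Without C(b) the carbonyl carbon is bonded to C(c) and lies β to C(d), so a cyclopentenone conjugate addition/enolate aldol builds the quaternary carbon and joins the halves. The one-carbon insertion then places the carbonyl one carbon further from C(d) and creates the tetrasubstituted alkene.
4. Forward order: ring B from (R)-carvone (two alkylations) → ring C by 7-endo epoxide opening → C(p) and C(u) by epoxidation, Wharton, Eschenmoser–Claisen and iodolactonisation → aldehyde; five-membered precursor of ring A by asymmetric conjugate addition; aldol union; ring expansion five → six; cross-metathesis, reduction, desilylation.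
5. Stereochemistry: C(r) from carvone (Criegee, retention); C(q) by alkylation anti to isopropenyl; the oxepane carbinol by Shi epoxidation; C(p) by convex-face epoxidation relayed through Wharton and a suprafacial Claisen; C(u) by cis-lactonisation; C(d) by ligand-controlled conjugate addition; C(a) by CBS reduction.

Key step: step 18

Remark on the structure: the given configuration puts the angular methyl on C(q) and the ring-fusion hydrogen on C(r) on the same face (cis-fused oxepane), so the C(r)–O bond is carried over with retention from carvone; an epoxide cascade would give the trans fusion.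
Remark on supply: 5-iodo-2-methylpent-2-ene is taken as purchasable; it is otherwise one Finkelstein step from the commercial bromide.

**Route**

Step 1
Reactants: 1 (R)-(−)-carvone; 2 5-iodo-2-methylpent-2-ene
Product: 4 (5R)-6-(4-methylpent-3-enyl)carvone as a mixture of epimers at the new centre, via lithium dienolate 3 (not isolated)
Conditions: LDA, THF, −78 °C; then 2, DMPU, −78 → 0 °C
Reagents that add atoms: none
Why: Kinetic deprotonation gives the cross-conjugated α'-enolate, which is C-alkylated by the primary iodide (enolate alkylation); the new centre is planarised again in step 2, so its configuration does not matter.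

Step 2
Reactants: 4 (5R)-6-(4-methylpent-3-enyl)carvone
Product: 6 6-methyl-6-(4-methylpent-3-enyl)carvone (5S,6R; methyl trans to isopropenyl), via lithium enolate 5 (not isolated)
Conditions: LDA, THF, −78 → 0 °C; then MeI, −78 °C → rt
Reagents that add atoms: iodomethane, CI
Why: Second enolate alkylation; MeI should approach the tetrasubstituted enolate anti to the neighbouring isopropenyl group, which allylic 1,2-strain holds pseudoaxial, so the methyl ends trans to isopropenyl and the side chain cis, which sets the angular quaternary carbon C(q).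

Step 3
Reactants: 6 6-methyl-6-(4-methylpent-3-enyl)carvone
Product: 7 side-chain (S)-epoxide of 6
Conditions: L-fructose-derived Shi ketone (30 mol %), Oxone, K2CO3, Bu4NHSO4, MeCN/CH2(OMe)2/aqueous borate buffer, 0 °C
Reagents that add atoms: potassium peroxymonosulfate (Oxone), [K+].[O-]S(=O)(=O)OO
Why: Shi asymmetric epoxidation; the chiral dioxirane attacks the electron-rich trisubstituted alkene much faster than the 1,1-disubstituted isopropenyl or the enone alkene, and catalyst control should give the (S)-epoxide whose CH–O becomes the oxepane carbinol.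

Step 4
Reactants: 7 side-chain (S)-epoxide of 6
Product: 10 hydroxy epoxy enone (ring OH cis to the epoxyalkyl chain), via methoxy hydroperoxide 8 (not isolated), via acetate 9 (not isolated)
Conditions: O3, CH2Cl2/MeOH, −78 °C; Ac2O, Et3N, DMAP, 0 °C → rt; then K2CO3, MeOH, 0 °C
Reagents that add atoms: ozone, [O-][O+]=O
Why: Ozone should cleave only the isopropenyl group (the enone alkene is electron-poor), acetylation of the α-methoxy hydroperoxide triggers a Criegee rearrangement in which the ring carbon migrates to oxygen with retention, and brief cold methanolysis (kept short to avoid retro-aldol opening of the β-hydroxy ketone) frees the alcohol, so the carvone stereocentre becomes C(r).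

Step 5
Reactants: 10 hydroxy epoxy enone
Product: 11 cis-fused oxepane enone carrying a TIPS ether on the oxepane carbinol
Conditions: TIPSOTf, 2,6-lutidine, MeNO2, −25 → 0 °C
Reagents that add atoms: triisopropylsilyl triflate, CC(C)[Si](C(C)C)(C(C)C)OS(=O)(=O)C(F)(F)F
Why: Silyl-triflate-promoted endo-selective hydroxy epoxide cyclisation: the silylated epoxide ionises at its tertiary carbon, the cis-disposed ring hydroxyl captures it (7-endo) while the secondary C–O bond is untouched (retention, silyl stays on that oxygen), giving the cis-fused oxepane.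

Step 6
Reactants: 11 cis-fused oxepane enone
Product: 12 α,β-epoxy ketone (epoxide oxygen syn to the angular methyl)
Conditions: 30% H2O2, NaOH, MeOH, 0 °C
Reagents that add atoms: hydrogen peroxide, OO
Why: Weitz–Scheffer nucleophilic epoxidation; hydroperoxide should add to the β-carbon from the convex face, anti to the ring-fusion oxygen and the oxepane ring (the same sense as in carvone).

Step 7
Reactants: 12 α,β-epoxy ketone
Product: 14 transposed allylic alcohol (OH on C(t); C(u)=C(p) alkene), via epoxy hydrazone 13 (not isolated)
Conditions: N2H4·H2O, AcOH (cat.), MeOH, 0 °C → rt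
Reagents that add atoms: none
Why: Wharton transposition; the epoxy hydrazone fragments with loss of N2, and because the C–O bond at C(t) is never broken its configuration is that of the epoxide.

Step 8
Reactants: 14 transposed allylic alcohol
Product: 16 γ,δ-unsaturated N,N-dimethylamide (acetamide arm on C(p) syn to the angular methyl), via ketene N,O-acetal 15 (not isolated)
Conditions: MeC(OMe)2NMe2, xylene, 140 °C
Reagents that add atoms: N,N-dimethylacetamide dimethyl acetal, COC(C)(OC)N(C)C
Why: Eschenmoser–Claisen rearrangement; the [3,3] shift is suprafacial, so the two-carbon arm is delivered to C(p) on the face that carried the allylic oxygen, which sets C(p).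

Step 9
Reactants: 16 γ,δ-unsaturated N,N-dimethylamide
Product: 18 cis-fused iodolactone, via iodo iminium lactone 17 (not isolated)
Conditions: I2, THF/H2O, rt; aqueous Na2S2O3/NaHCO3 work-up
Reagents that add atoms: iodine, II; water, O
Why: Iodolactonisation of a γ,δ-unsaturated amide; the amide oxygen attacks the tertiary alkene carbon C(u) (5-exo, Markovnikov) anti to iodine, and since the five-membered ring can only be cis-fused the tertiary C–O bond is set syn to the arm on C(p).

Step 10
Reactants: 18 cis-fused iodolactone
Product: 19 diol (primary alcohol on the linker, tertiary alcohol at C(u))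
Conditions: LiAlH4, THF, 0 °C → reflux; aqueous potassium sodium tartrate work-up
Reagents that add atoms: none
Why: Hydride reduction opens the lactone to the diol and removes iodine, either by direct substitution or through the trans-diaxial epoxide that reopens at the secondary carbon; both paths leave the C(u) carbinol configuration intact.

Step 11
Reactants: 19 diol
Product: 20 bis(triethylsilyl) ether
Conditions: TESOTf, 2,6-lutidine, CH2Cl2, 0 °C → rt
Reagents that add atoms: triethylsilyl triflate, CC[Si](CC)(CC)OS(=O)(=O)C(F)(F)F
Why: Silyl triflate silylation protects the primary and the tertiary alcohol; the tertiary one must be masked so that it cannot add to the enone or displace the mesylate after fragment union.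

Step 12
Reactants: 20 bis(triethylsilyl) ether
Product: 21 aldehyde (tertiary TES and secondary TIPS ethers retained)
Conditions: (COCl)2, DMSO, CH2Cl2, −78 → −30 °C; Et3N, −78 °C → rt
Reagents that add atoms: none
Why: Under Swern conditions a primary triethylsilyl ether is oxidised directly to the aldehyde while tertiary and hindered secondary silyl ethers are left alone (selective oxidative desilylation).

Step 13
Reactants: 22 3-ethoxycyclopent-2-en-1-one; 23 but-3-enylmagnesium bromide
Product: 25 3-(but-3-enyl)cyclopent-2-en-1-one, via 1,2-adduct 24 (not isolated)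
Conditions: THF, 0 °C → rt; then 1 M HCl
Reagents that add atoms: none
Why: Stork–Danheiser sequence; 1,2-addition to the vinylogous ester and acid hydrolysis with loss of ethanol transpose the carbonyl and give the β-substituted enone.

Step 14
Reactants: 25 3-(but-3-enyl)cyclopent-2-en-1-one
Product: 27 trimethylsilyl enol ether of (S)-3-(but-3-enyl)-3-methylcyclopentanone (double bond towards the quaternary carbon), via dimethylaluminium enolate 26 (not isolated)
Conditions: Me3Al, Cu(OTf)2 (5 mol %), chiral sulfonate-bearing N-heterocyclic carbene ligand (5 mol %, from its imidazolinium salt), THF, −78 °C; then TMSOTf, −78 → 0 °C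
Reagents that add atoms: trimethylaluminium, C[Al](C)C; trimethylsilyl triflate, C[Si](C)(C)OS(=O)(=O)C(F)(F)F
Why: Copper-catalysed asymmetric conjugate addition of Me3Al to a β-alkyl cyclopentenone creates the quaternary carbon C(d) under ligand control (ligand enantiomer chosen for S), and silyl triflate trapping fixes the enolate regiochemistry.

Step 15
Reactants: 27 trimethylsilyl enol ether; 21 aldehyde
Product: 29 β-hydroxy ketone (mixture at the two new centres), via lithium enolate 28 (not isolated)
Conditions: MeLi, THF, 0 °C; then 21, −78 °C; NH4Cl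
Reagents that add atoms: none
Why: Methyllithium cleaves the enol silane to the regiodefined lithium enolate, which adds to the aldehyde (directed aldol addition); both new centres are removed in steps 16 and 17.

Step 16
Reactants: 29 β-hydroxy ketone
Product: 31 2-alkylidenecyclopentanone (exocyclic enone; geometry immaterial), via mesylate 30 (not isolated)
Conditions: MsCl, Et3N, CH2Cl2, 0 °C; then DBU, rt
Reagents that add atoms: none
Why: Mesylation and base-induced β-elimination through the enolate complete the aldol condensation and place the alkene between C(c) and the linker carbon.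

Step 17
Reactants: 31 2-alkylidenecyclopentanone
Product: 32 tetrasubstituted dimethylphenylsilyl enol ether
Conditions: [(Ph3P)CuH]6 (5 mol %), PhMe2SiH, toluene, rt
Reagents that add atoms: dimethylphenylsilane, C[SiH](C)c1ccccc1
Why: Copper hydride-catalysed 1,4-hydrosilylation puts hydride on the exocyclic β-carbon and silicon on oxygen, which should give the enol silane regiospecifically between the carbonyl carbon and C(c) and leave the isolated terminal alkene alone.

Step 18
Reactants: 32 tetrasubstituted dimethylphenylsilyl enol ether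
Product: 34 ring-expanded 2-methylcyclohex-2-enone, via chlorocyclopropane 33 (not isolated)
Conditions: CH3CHCl2, n-BuLi, Et2O, −40 → −20 °C; then Et3N, toluene, 110 °C
Reagents that add atoms: 1,1-dichloroethane, CC(Cl)Cl
Why: Butyllithium deprotonates 1,1-dichloroethane and α-elimination of LiCl gives chloro(methyl)carbene, which adds [2+1] to the enol silane double bond (carbonyl carbon=C(c)) to give siloxy chlorocyclopropane 33; on heating, chloride leaves as the bond between the siloxy carbon and C(c) opens in a disrotatory cyclopropyl-to-allyl cation process assisted by the siloxy oxygen, and loss of the silyl group from the resulting 1-siloxyallyl cation (an O-silylated enone) gives the enone with the carbene carbon inserted as C(b). The closest known reaction type is the halocarbene one-carbon ring expansion of cyclic silyl enol ethers, whose chloro(methyl)carbene version gives α-methyl enones. The cyclopropane is a temporary ring closed by cheletropic addition; the six-membered ring is not closed but arises when the zero bridge of the bicyclo[3.1.0]hexane is cut (five → six). No stereocentre is created in the product, since the three cyclopropane carbons end as carbonyl or alkene carbons and the neighbouring quaternary carbon C(d) is not touched. Regiochemistry is fixed by the enol silane position set in step 17, chemoselectivity over the terminal alkene rests on the far higher nucleophilicity of the enol ether, and the epimer with chlorine endo to the five-membered ring, which the carbenoid is expected to favour, is the one whose ionisation is stereoelectronically allowed in the fused system.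

Step 19
Reactants: 34 ring-expanded 2-methylcyclohex-2-enone
Product: 35 enone with the 4-methylpent-3-enyl side chain
Conditions: 2-methylbut-2-ene (excess), second-generation Grubbs catalyst (5 mol %), CH2Cl2, 40 °C
Reagents that add atoms: 2-methylbut-2-ene, CC=C(C)C
Why: Olefin cross-metathesis of the terminal alkene with excess 2-methylbut-2-ene installs the trisubstituted terminus; the tetrasubstituted enone alkene is inert.

Step 20
Reactants: 35 enone with the 4-methylpent-3-enyl side chain
Product: 36 (R)-allylic alcohol (bis-silyl ether)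
Conditions: (S)-2-methyl-CBS-oxazaborolidine, catecholborane, toluene, −78 °C
Reagents that add atoms: none
Why: Corey–Bakshi–Shibata reduction; with the α-methyl alkenyl side as the large group the (S)-oxazaborolidine should give the (R)-carbinol C(a) under reagent control, and catecholborane avoids hydroboration of the alkenes.

Step 21
Reactants: 36 (R)-allylic alcohol (bis-silyl ether)
Product: 37 target compound
Conditions: Bu4NF, THF, 60 °C
Reagents that add atoms: none
Why: Fluoride-mediated desilylation removes the tertiary TES and the hindered secondary TIPS ether under basic conditions that should not ionise the allylic alcohol.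

**Compound list**

1 | (R)-(−)-carvone | CC1=CC[C@H](CC1=O)C(C)=C | starting material
2 | 5-iodo-2-methylpent-2-ene | CC(C)=CCCI | starting material
3 | lithium dienolate of carvone (kinetic α'-enolate) | CC1=CC[C@@H](C(C)=C)C=C1O[Li] | intermediate
4 | (5R)-6-(4-methylpent-3-enyl)carvone, epimers at C6 | CC1=CC[C@@H](C(C)=C)C(CCC=C(C)C)C1=O | intermediate
5 | lithium enolate of 4 | CC1=CC[C@@H](C(C)=C)C(CCC=C(C)C)=C1O[Li] | intermediate
6 | (5S,6R)-2,6-dimethyl-6-(4-methylpent-3-enyl)-5-(prop-1-en-2-yl)cyclohex-2-en-1-one (6-methyl trans to isopropenyl) | O=C1[C@](C)(CCC=C(C)C)[C@H](C(C)=C)CC=C1C | intermediate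
7 | side-chain (S)-epoxide of 6 | O=C1[C@](C)(CC[C@@H]2OC2(C)C)[C@H](C(C)=C)CC=C1C | intermediate
8 | α-methoxy hydroperoxide from ozonolysis of 7 | O=C1[C@](C)(CC[C@@H]2OC2(C)C)[C@H](C(C)(OC)OO)CC=C1C | intermediate
9 | ring acetate (Criegee product) | O=C1[C@](C)(CC[C@@H]2OC2(C)C)[C@H](OC(C)=O)CC=C1C | intermediate
10 | hydroxy epoxy enone (OH cis to the epoxyalkyl chain, trans to the angular methyl) | O=C1[C@](C)(CC[C@@H]2OC2(C)C)[C@H](O)CC=C1C | intermediate
11 | cis-fused oxepane enone, TIPS ether on the oxepane carbinol | O=C1[C@]2(C)CC[C@H](O[Si](C(C)C)(C(C)C)C(C)C)C(C)(C)O[C@@H]2CC=C1C | intermediate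
12 | α,β-epoxy ketone (epoxide syn to the angular methyl) | O=C1[C@]2(C)CC[C@H](O[Si](C(C)C)(C(C)C)C(C)C)C(C)(C)O[C@@H]2C[C@H]3O[C@@]13C | intermediate
13 | epoxy hydrazone | NN=C1[C@]2(C)CC[C@H](O[Si](C(C)C)(C(C)C)C(C)C)C(C)(C)O[C@@H]2C[C@H]3O[C@@]13C | intermediate
14 | transposed allylic alcohol | C1=C(C)[C@H](O)C[C@H]2OC(C)(C)[C@@H](O[Si](C(C)C)(C(C)C)C(C)C)CC[C@@]12C | intermediate
15 | ketene N,O-acetal of 14 | C1=C(C)[C@H](OC(=C)N(C)C)C[C@H]2OC(C)(C)[C@@H](O[Si](C(C)C)(C(C)C)C(C)C)CC[C@@]12C | intermediate
16 | γ,δ-unsaturated N,N-dimethylamide | CN(C)C(=O)C[C@H]1[C@]2(C)CC[C@H](O[Si](C(C)C)(C(C)C)C(C)C)C(C)(C)O[C@@H]2CC=C1C | intermediate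
17 | iodo iminium lactone iodide | C[N+](C)=C1C[C@H]2[C@]3(C)CC[C@H](O[Si](C(C)C)(C(C)C)C(C)C)C(C)(C)O[C@@H]3C[C@H](I)[C@@]2(C)O1.[I-] | intermediate
18 | cis-fused iodolactone (iodine anti to the lactone oxygen) | O=C1C[C@H]2[C@]3(C)CC[C@H](O[Si](C(C)C)(C(C)C)C(C)C)C(C)(C)O[C@@H]3C[C@H](I)[C@@]2(C)O1 | intermediate
19 | diol (2-hydroxyethyl arm on C(p), tertiary OH at C(u)) | OCC[C@H]1[C@]2(C)CC[C@H](O[Si](C(C)C)(C(C)C)C(C)C)C(C)(C)O[C@@H]2CC[C@@]1(C)O | intermediate
20 | bis(triethylsilyl) ether of 19 | CC[Si](CC)(CC)OCC[C@H]1[C@]2(C)CC[C@H](O[Si](C(C)C)(C(C)C)C(C)C)C(C)(C)O[C@@H]2CC[C@@]1(C)O[Si](CC)(CC)CC | intermediate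
21 | aldehyde (tertiary TES, secondary TIPS) | O=CC[C@H]1[C@]2(C)CC[C@H](O[Si](C(C)C)(C(C)C)C(C)C)C(C)(C)O[C@@H]2CC[C@@]1(C)O[Si](CC)(CC)CC | intermediate
22 | 3-ethoxycyclopent-2-en-1-one | CCOC1=CC(=O)CC1 | starting material
23 | but-3-enylmagnesium bromide | C=CCC[Mg]Br | starting material
24 | 1,2-adduct, bromomagnesium 1-(but-3-enyl)-3-ethoxycyclopent-2-en-1-olate | CCOC1=CC(O[Mg]Br)(CCC=C)CC1 | intermediate
25 | 3-(but-3-enyl)cyclopent-2-en-1-one | O=C1C=C(CCC=C)CC1 | intermediate
26 | dimethylaluminium enolate of (S)-3-(but-3-enyl)-3-methylcyclopentanone | C=CCC[C@@]1(C)CCC(O[Al](C)C)=C1 | intermediate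
27 | (S)-3-(but-3-enyl)-3-methyl-1-(trimethylsilyloxy)cyclopent-1-ene | C=CCC[C@@]1(C)CCC(O[Si](C)(C)C)=C1 | intermediate
28 | lithium enolate from 27 | C=CCC[C@@]1(C)CCC(O[Li])=C1 | intermediate
29 | β-hydroxy ketone (aldol adduct, mixture at the two new centres) | C=CCC[C@@]1(C)CCC(=O)C1C(O)C[C@H]1[C@]2(C)CC[C@H](O[Si](C(C)C)(C(C)C)C(C)C)C(C)(C)O[C@@H]2CC[C@@]1(C)O[Si](CC)(CC)CC | intermediate
30 | mesylate of 29 | C=CCC[C@@]1(C)CCC(=O)C1C(OS(C)(=O)=O)C[C@H]1[C@]2(C)CC[C@H](O[Si](C(C)C)(C(C)C)C(C)C)C(C)(C)O[C@@H]2CC[C@@]1(C)O[Si](CC)(CC)CC | intermediate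
31 | 2-alkylidenecyclopentanone (alkene geometry not defined) | C=CCC[C@@]1(C)CCC(=O)C1=CC[C@H]1[C@]2(C)CC[C@H](O[Si](C(C)C)(C(C)C)C(C)C)C(C)(C)O[C@@H]2CC[C@@]1(C)O[Si](CC)(CC)CC | intermediate
32 | tetrasubstituted dimethylphenylsilyl enol ether | C=CCC[C@@]1(C)CCC(O[Si](C)(C)c3ccccc3)=C1CC[C@H]1[C@]2(C)CC[C@H](O[Si](C(C)C)(C(C)C)C(C)C)C(C)(C)O[C@@H]2CC[C@@]1(C)O[Si](CC)(CC)CC | intermediate
33 | siloxy chlorocyclopropane (6-chloro-6-methyl-1-siloxybicyclo[3.1.0]hexane core, epimers) | C=CCC[C@@]1(C)CCC2(O[Si](C)(C)c3ccccc3)C(C)(Cl)C12CC[C@H]1[C@]2(C)CC[C@H](O[Si](C(C)C)(C(C)C)C(C)C)C(C)(C)O[C@@H]2CC[C@@]1(C)O[Si](CC)(CC)CC | intermediate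
34 | ring-expanded 2-methylcyclohex-2-enone (but-3-enyl side chain) | C=CCC[C@@]1(C)CCC(=O)C(C)=C1CC[C@H]1[C@]2(C)CC[C@H](O[Si](C(C)C)(C(C)C)C(C)C)C(C)(C)O[C@@H]2CC[C@@]1(C)O[Si](CC)(CC)CC | intermediate
35 | enone with 4-methylpent-3-enyl side chain | CC(C)=CCC[C@@]1(C)CCC(=O)C(C)=C1CC[C@H]1[C@]2(C)CC[C@H](O[Si](C(C)C)(C(C)C)C(C)C)C(C)(C)O[C@@H]2CC[C@@]1(C)O[Si](CC)(CC)CC | intermediate
36 | (R)-allylic alcohol, bis-silyl ether | CC(C)=CCC[C@@]1(C)CC[C@@H](O)C(C)=C1CC[C@H]1[C@]2(C)CC[C@H](O[Si](C(C)C)(C(C)C)C(C)C)C(C)(C)O[C@@H]2CC[C@@]1(C)O[Si](CC)(CC)CC | intermediate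
37 | target compound | CC(C)=CCC[C@@]1(C)CC[C@@H](O)C(C)=C1CC[C@H]1[C@]2(C)CC[C@H](O)C(C)(C)O[C@@H]2CC[C@@]1(C)O | target

**Summary**

Total step count: 21. Longest linear sequence: 19 steps (steps 1–12, then 15–21, from carvone).

Steps most likely to fail:

1. Step 18. The tetrasubstituted enol silane next to a quaternary carbon may be cyclopropanated so slowly that the carbene is lost by 1,2-hydrogen shift and butyllithium cleaves the enol silane; the exo-chloro epimer may also fail to open. Fallback, setting out from 32: a dihalocarbene, which has no hydrogen-shift exit and always carries an endo halogen, is used and the methyl group is brought in afterwards by cross-coupling. CHBr3/KOtBu in hexane should give the dibromocyclopropane F1, which on warming in toluene opens with loss of the silyl bromide to the 2-bromo enone F2. Stille methylation of F2 (Me4Sn, Pd(PPh3)4, CuI, NMP) returns to the route at 34.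

2. Step 5. The ring hydroxyl may attack the secondary epoxide carbon (6-exo) and give the tetrahydropyran, or be silylated before it cyclises. Fallback, setting out from 10: the exo pathway is removed by making the CMe2 carbon the only electrophilic site. Diethylaluminium 2,2,6,6-tetramethylpiperidide should isomerise the epoxide to the secondary allylic alcohol F3 (retention at the carbinol carbon). Selective silylation of the less hindered hydroxyl (TIPSOTf, 2,6-lutidine, −78 °C) gives the allylic silyl ether F4. Intramolecular alkoxymercuration with Hg(O2CCF3)2 closes the oxepane at the tertiary carbon to the organomercurial F5, and Bu3SnH demercuration returns to the route at 11.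

3. Step 7. Hydrazone formation at a carbonyl flanked by two fully substituted carbons may be too slow, letting hydrazine open the epoxide instead. Fallback, setting out from 12: the transposition is done by radical fragmentation in place of a hydrazone. NaBH4 reduces the ketone to the epoxy alcohol F6, and NaH/CS2/MeI converts it to the xanthate F7. Bu3SnH/AIBN generates the carbinyl radical, which opens the adjacent epoxide to the alkene and an alkoxy radical that is reduced, returning to the route at 14.

Further compounds
F1 | step 18 | dibromocyclopropane adduct of 32 | C=CCC[C@@]1(C)CCC2(O[Si](C)(C)c3ccccc3)C(Br)(Br)C12CC[C@H]1[C@]2(C)CC[C@H](O[Si](C(C)C)(C(C)C)C(C)C)C(C)(C)O[C@@H]2CC[C@@]1(C)O[Si](CC)(CC)CC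
F2 | step 18 | 2-bromocyclohex-2-enone analogue of 34 | C=CCC[C@@]1(C)CCC(=O)C(Br)=C1CC[C@H]1[C@]2(C)CC[C@H](O[Si](C(C)C)(C(C)C)C(C)C)C(C)(C)O[C@@H]2CC[C@@]1(C)O[Si](CC)(CC)CC
F3 | step 5 | secondary allylic alcohol (isopropenyl carbinol) with free ring hydroxyl | O=C1[C@](C)(CC[C@H](O)C(C)=C)[C@H](O)CC=C1C
F4 | step 5 | TIPS ether of F3 at the allylic hydroxyl | O=C1[C@](C)(CC[C@H](O[Si](C(C)C)(C(C)C)C(C)C)C(C)=C)[C@H](O)CC=C1C
F5 | step 5 | oxepane alkylmercury trifluoroacetate | O=C1[C@]2(C)CC[C@H](O[Si](C(C)C)(C(C)C)C(C)C)C(C)(C[Hg]OC(=O)C(F)(F)F)O[C@@H]2CC=C1C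
F6 | step 7 | epoxy alcohol from reduction of 12 | OC1[C@]2(C)CC[C@H](O[Si](C(C)C)(C(C)C)C(C)C)C(C)(C)O[C@@H]2C[C@H]3O[C@@]13C
F7 | step 7 | S-methyl xanthate of F6 | CSC(=S)OC1[C@]2(C)CC[C@H](O[Si](C(C)C)(C(C)C)C(C)C)C(C)(C)O[C@@H]2C[C@H]3O[C@@]13C
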